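**Strategy.** The route rests on cutting the geranyl chain between its benzylic carbon C1'' (the CH2 on ring A carbon C3', flanked by the C2' hydroxyl and the C4' methoxy group) and the vinylic carbon C2''. The key step exploits the (E)-2-methylalk-1-enyl pattern of the C2''=C3'' alkene: zirconium-catalysed syn-methylalumination of 6-methylhept-5-en-1-yne installs the C3'' methyl branch and the E geometry, and the alkenylalane is cross-coupled in the same flask, under zerovalent palladium catalysis, with a ring A benzylic bromide. The precursors are therefore a terminal enyne and 2-acetoxy-3-(bromomethyl)-4-methoxyacetophenone; a final Claisen–Schmidt condensation with 4-hydroxybenzaldehyde builds the chalcone.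

Key step: step 5

Remark: primed locants refer to ring A, doubly primed locants to the geranyl chain; compounds 1, 5 and 9 and the reagents named are taken as catalogue chemicals.

Step 1
Reactants: 1 2,4-dihydroxy-3-methylacetophenone
Product: 2 2-hydroxy-4-methoxy-3-methylacetophenone
Conditions: MeI (1.1 equiv), K2CO3 (1.2 equiv), acetone, reflux
Reagents that add atoms: iodomethane, CI
Why: Williamson etherification should be selective for the 4-OH because the 2-OH is tied up in a hydrogen bond to the acetyl carbonyl and is the poorer nucleophile.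

Step 2
Reactants: 2 2-hydroxy-4-methoxy-3-methylacetophenone
Product: 3 6-acetyl-3-methoxy-2-methylphenyl acetate
Conditions: Ac2O, pyridine, DMAP (cat.), rt to 50 °C
Reagents that add atoms: acetic anhydride, CC(=O)OC(C)=O
Why: DMAP-catalysed O-acetylation masks the phenol, which lowers the ring's reactivity towards electrophilic bromine and gives an ester that the hydroxide of the last step removes.

Step 3
Reactants: 3 6-acetyl-3-methoxy-2-methylphenyl acetate
Product: 4 6-acetyl-2-(bromomethyl)-3-methoxyphenyl acetate
Conditions: NBS (1.05 equiv), AIBN (5 mol %), PhCF3, 80 °C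
Reagents that add atoms: N-bromosuccinimide, O=C1CCC(=O)N1Br
Why: Wohl–Ziegler radical bromination should take the only benzylic methyl group, since the acetoxy and para-acetyl groups damp nuclear bromination in a non-polar medium.

Step 4
Reactants: 5 5-bromo-2-methylpent-2-ene
Product: 6 6-methylhept-5-en-1-yne
Conditions: LiC≡CH·H2N(CH2)2NH2 (1.5 equiv), DMSO, 10 °C to rt
Reagents that add atoms: lithium acetylide ethylenediamine complex, [Li]C#C.NCCN
Why: SN2 alkylation of the acetylide by the primary homoallylic bromide in DMSO should give the terminal enyne.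

Step 5
Reactants: 6 6-methylhept-5-en-1-yne; 4 6-acetyl-2-(bromomethyl)-3-methoxyphenyl acetate
Product: 8 6-acetyl-2-[(2E)-3,7-dimethylocta-2,6-dien-1-yl]-3-methoxyphenyl acetate, via alkenyldimethylalane 7 (not isolated)
Conditions: 6 (1.3 equiv), AlMe3 (2.0 equiv), Cp2ZrCl2 (0.2 equiv), CH2Cl2, 0 °C to rt; volatiles and excess AlMe3 removed in vacuo; then 4 (1.0 equiv), Pd(PPh3)4 (5 mol %), THF, 0 °C to rt
Reagents that add atoms: trimethylaluminium, C[Al](C)C
Why: Cp2ZrCl2 and AlMe3 form a methylzirconium species that adds methyl and metal syn across the terminal alkyne of 6 with the metal on the terminal carbon, and exchange to aluminium gives alane 7 with the new methyl and Al cis; oxidative addition of the benzylic C–Br bond of 4 to zerovalent palladium, transfer of the alkenyl group from Al to Pd and reductive elimination should then form the C1''–C2'' bond with retention of alkene geometry. The closest known reaction type is the Negishi zirconium-catalysed carboalumination followed by palladium- or nickel-catalysed cross-coupling of alkenylalanes with benzylic halides, as used for polyprenylated arenes and quinones. No ring is closed and no stereocentre is formed; the E geometry of C2''=C3'' follows from the syn addition and the stereoretentive coupling. The step needs regioselective methylalumination (secured by the terminal alkyne, the remote trisubstituted alkene being inert) and chemoselectivity for C–Br over the aryl ketone and the acetate (secured by the low carbonyl reactivity of the neutral, THF-solvated alkenyldimethylalane once excess AlMe3 has been stripped off).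

Step 6
Reactants: 8 6-acetyl-2-[(2E)-3,7-dimethylocta-2,6-dien-1-yl]-3-methoxyphenyl acetate; 9 4-hydroxybenzaldehyde
Product: 11 xanthoangelol F, via geranylated phenol 10 (not isolated)
Conditions: KOH (50% aq., 8 equiv), EtOH, 0 °C then rt; 1 M HCl to pH 5
Reagents that add atoms: none
Why: Hydroxide should first saponify the aryl acetate to phenol 10, whose methyl ketone enolate then undergoes Claisen–Schmidt aldol condensation with 9 and E1cB dehydration to the thermodynamically preferred E enone.

**Compound list**

1 | 2,4-dihydroxy-3-methylacetophenone | CC(=O)c1ccc(O)c(C)c1O | starting material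
2 | 2-hydroxy-4-methoxy-3-methylacetophenone | CC(=O)c1ccc(OC)c(C)c1O | intermediate
3 | 6-acetyl-3-methoxy-2-methylphenyl acetate (2-acetoxy-4-methoxy-3-methylacetophenone) | CC(=O)Oc1c(C)c(OC)ccc1C(C)=O | intermediate
4 | 6-acetyl-2-(bromomethyl)-3-methoxyphenyl acetate (2-acetoxy-3-(bromomethyl)-4-methoxyacetophenone) | CC(=O)Oc1c(CBr)c(OC)ccc1C(C)=O | intermediate
5 | 5-bromo-2-methylpent-2-ene | CC(C)=CCCBr | starting material
6 | 6-methylhept-5-en-1-yne | C#CCCC=C(C)C | intermediate
7 | [(1E)-2,6-dimethylhepta-1,5-dien-1-yl]dimethylalane | C[Al](C)/C=C(\C)CCC=C(C)C | intermediate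
8 | 6-acetyl-2-[(2E)-3,7-dimethylocta-2,6-dien-1-yl]-3-methoxyphenyl acetate | CC(=O)Oc1c(C/C=C(\C)CCC=C(C)C)c(OC)ccc1C(C)=O | intermediate
9 | 4-hydroxybenzaldehyde | O=Cc1ccc(O)cc1 | starting material
10 | 1-{3-[(2E)-3,7-dimethylocta-2,6-dien-1-yl]-2-hydroxy-4-methoxyphenyl}ethan-1-one | CC(=O)c1ccc(OC)c(C/C=C(\C)CCC=C(C)C)c1O | intermediate
11 | xanthoangelol F, (2E)-1-{3-[(2E)-3,7-dimethylocta-2,6-dien-1-yl]-2-hydroxy-4-methoxyphenyl}-3-(4-hydroxyphenyl)prop-2-en-1-one | COc1ccc(C(=O)/C=C/c2ccc(O)cc2)c(O)c1C/C=C(\C)CCC=C(C)C | target

**Step count and risks**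

Total step count: 6. Longest linear sequence: 5 steps (steps 1, 2, 3, 5, 6).

Steps most likely to fail:

Step 5. Aluminium-bound methyl or alkenyl groups may add to the aryl ketone of 4, or the benzylic bromide may homocouple, so that the cross-coupling is eroded. The fallback sets out from 6 and 4 and comes back at 8, with the roles of the partners reversed. Alane 7, made from 6 as before, would be quenched with I2 (THF, −30 to 0 °C) to give (1E)-1-iodo-2,6-dimethylhepta-1,5-diene F1. Bromide 4 would be converted by zinc dust and LiCl (THF, 0 °C to rt) into [2-(acetyloxy)-3-acetyl-6-methoxyphenyl]methylzinc bromide F2, a class of reagent that tolerates ketones and esters. Negishi coupling of F2 with F1 (Pd(OAc)2, SPhos, THF, rt) should then give 8.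

Step 3. Electrophilic bromination of ring A at C5', ortho to the methoxy group, or over-bromination at the benzylic carbon may compete with the radical chain. The fallback sets out from 1 and comes back at 10, postponing the O-methylation so that the ring carries no ether donor during bromination. Compound 1 would be diacetylated (Ac2O, pyridine, DMAP) to 4-acetyl-2-methyl-1,3-phenylene diacetate F3 and brominated (NBS, AIBN, PhCF3, 80 °C) to 4-acetyl-2-(bromomethyl)-1,3-phenylene diacetate F4. Coupling of F4 with alane 7 under the conditions of step 5 should give 4-acetyl-2-[(2E)-3,7-dimethylocta-2,6-dien-1-yl]-1,3-phenylene diacetate F5. Methanolysis (K2CO3 cat., MeOH, rt) would give 1-{3-[(2E)-3,7-dimethylocta-2,6-dien-1-yl]-2,4-dihydroxyphenyl}ethan-1-one F6. Selective methylation of its non-chelated 4-OH (MeI, K2CO3, acetone) should give phenol 10, which would then be condensed with 9 under the KOH conditions of step 6.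

Step 6. The phenoxide of 9 is a deactivated electrophile, so the aldol condensation may stall, and prolonged exposure to base may cause conjugate cyclisation of the 2'-phenoxide to the flavanone. The fallback sets out from 9 and 8 and comes back at 11. Aldehyde 9 would be protected (3,4-dihydro-2H-pyran, PPTS, CH2Cl2) as racemic 4-(oxan-2-yloxy)benzaldehyde F7. Condensation of F7 with 8 (KOH, EtOH, rt, acetate cleaved in the same flask) should give (2E)-1-{3-[(2E)-3,7-dimethylocta-2,6-dien-1-yl]-2-hydroxy-4-methoxyphenyl}-3-[4-(oxan-2-yloxy)phenyl]prop-2-en-1-one F8. Mild acetal exchange (PPTS, MeOH, 40 °C), which the geranyl chain should survive, would release 11.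

Further compounds
F1 | step 5 | (1E)-1-iodo-2,6-dimethylhepta-1,5-diene | I/C=C(\C)CCC=C(C)C
F2 | step 5 | [2-(acetyloxy)-3-acetyl-6-methoxyphenyl]methylzinc bromide | CC(=O)Oc1c(C[Zn]Br)c(OC)ccc1C(C)=O
F3 | step 3 | 4-acetyl-2-methyl-1,3-phenylene diacetate | CC(=O)Oc1ccc(C(C)=O)c(OC(C)=O)c1C
F4 | step 3 | 4-acetyl-2-(bromomethyl)-1,3-phenylene diacetate | CC(=O)Oc1ccc(C(C)=O)c(OC(C)=O)c1CBr
F5 | step 3 | 4-acetyl-2-[(2E)-3,7-dimethylocta-2,6-dien-1-yl]-1,3-phenylene diacetate | CC(=O)Oc1ccc(C(C)=O)c(OC(C)=O)c1C/C=C(\C)CCC=C(C)C
F6 | step 3 | 1-{3-[(2E)-3,7-dimethylocta-2,6-dien-1-yl]-2,4-dihydroxyphenyl}ethan-1-one | CC(=O)c1ccc(O)c(C/C=C(\C)CCC=C(C)C)c1O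
F7 | step 6 | 4-(oxan-2-yloxy)benzaldehyde | O=Cc1ccc(OC2CCCCO2)cc1
F8 | step 6 | (2E)-1-{3-[(2E)-3,7-dimethylocta-2,6-dien-1-yl]-2-hydroxy-4-methoxyphenyl}-3-[4-(oxan-2-yloxy)phenyl]prop-2-en-1-one | COc1ccc(C(=O)/C=C/c2ccc(OC3CCCCO3)cc2)c(O)c1C/C=C(\C)CCC=C(C)C
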